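**Retrosynthetic overview**
Core numbering: C1 bridgehead carbinol, C2, C3 amide carbon, C4 and C6 carbinols, C5 bridgehead, C7–C8 oxirane, C9 bridging ketone.
The target is taken back through PMB removal at C1, hydroxyl-directed epoxidation of a C7=C8 alkene and a Wharton transposition (C8 ketone with C6–C7 oxirane → C6 carbinol with C7=C8) to a bicyclo[3.3.1]nonane-8,9-dione ketol.
The strategy rests on one feature: ring A (C1–C2–C3–C4–C5–C9) is a three-carbon amino alcohol unit C2–C3–C4 spanning the two α-carbons C1 and C5 of the C9 ketone. The ketol is therefore cut at C1–C2 and C4–C5 into 2-(4-methoxybenzyloxy)cyclohexane-1,3-dione and a 2-amidoacrolein that already carries the (E)-dec-2-enamide.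
Ring order: ring B (C1, C9, C5, C6, C7, C8) is the purchased cyclohexanedione; ring A is closed by the Michael–aldol annulation; the oxirane is made in the penultimate step.
The dione comes from cyclohexane-1,3-dione by diazo transfer and Rh-catalysed O–H insertion; the amidoacrolein comes from DL-serine methyl ester and (E)-dec-2-enoic acid.

Key step: step 7

Remark: the sense of induction of the chiral phosphoric acid in step 7 cannot be fixed in advance; the (R) acid is written, and its (S) antipode would be used if it selected the other enantiotopic ketone.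
Remark: compound 4 is drawn as the diketone but should exist mainly as its enol, 3-hydroxy-2-(4-methoxybenzyloxy)cyclohex-2-enone.
Remark: DL-serine methyl ester is used as its commercial hydrochloride and freed in the flask by the amine base.

**Step 1**
Reactants: 1 cyclohexane-1,3-dione
Product: 2 2-diazocyclohexane-1,3-dione
Conditions: p-ABSA, Et3N, MeCN, 0 °C → rt
Reagents that add atoms: 4-acetamidobenzenesulfonyl azide (p-ABSA), CC(=O)Nc1ccc(cc1)S(=O)(=O)N=[N+]=[N-]
Why: Regitz diazo transfer: the triethylammonium enolate of the 1,3-dione attacks the terminal nitrogen of the sulfonyl azide and the triazene collapses to the stabilized 2-diazo dione and the sulfonamide.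

**Step 2**
Reactants: 2 2-diazocyclohexane-1,3-dione; 3 4-methoxybenzyl alcohol
Product: 4 2-(4-methoxybenzyloxy)cyclohexane-1,3-dione
Conditions: Rh2(OAc)4 (1 mol%), PhH, 80 °C
Reagents that add atoms: none
Why: Rh(II)-carbenoid O–H insertion: the acceptor/acceptor carbenoid should be captured by the primary alcohol (oxonium ylide, then 1,2-proton shift) faster than it undergoes Wolff rearrangement or adds to the anisyl ring, and this avoids the O- versus C-alkylation problem of alkylating a 2-hydroxy dione.

**Step 3**
Reactants: 5 DL-serine methyl ester hydrochloride; 6 (E)-dec-2-enoic acid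
Product: 7 methyl N-[(E)-dec-2-enoyl]-DL-serinate
Conditions: EDC·HCl, HOBt, iPr2NEt, CH2Cl2, 0 °C → rt
Reagents that add atoms: none
Why: Carbodiimide/HOBt amide coupling acylates the amine in preference to the primary hydroxyl, and racemic serine suffices because its stereocentre is removed in step 4.

**Step 4**
Reactants: 7 methyl N-[(E)-dec-2-enoyl]-DL-serinate
Product: 9 methyl 2-[(E)-dec-2-enamido]acrylate, via methyl N-[(E)-dec-2-enoyl]-O-(methylsulfonyl)-DL-serinate 8 (not isolated)
Conditions: MsCl, Et3N (3 equiv), CH2Cl2, 0 °C → rt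
Reagents that add atoms: none
Why: O-Mesylation followed by E1cB β-elimination under the same amine base is the standard dehydration of N-acyl serine esters to dehydroalanine esters, driven by the acidity of the α-hydrogen and by conjugation in the product.

**Step 5**
Reactants: 9 methyl 2-[(E)-dec-2-enamido]acrylate
Product: 10 N-(3-hydroxyprop-1-en-2-yl)-(E)-dec-2-enamide
Conditions: DIBAL-H (3.5 equiv), CH2Cl2, −78 °C; aq. Rochelle salt
Reagents that add atoms: none
Why: DIBAL-H 1,2-reduction of the acrylate ester at −78 °C should give the allylic alcohol, while the secondary amide is first deprotonated to an aluminium amidate that is inert to hydride and shields the conjugated decenoyl C=C.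

**Step 6**
Reactants: 10 N-(3-hydroxyprop-1-en-2-yl)-(E)-dec-2-enamide
Product: 11 N-(3-oxoprop-1-en-2-yl)-(E)-dec-2-enamide
Conditions: activated MnO2, CH2Cl2, rt; filter, use at once
Reagents that add atoms: none
Why: Activated MnO2 oxidation of the primary allylic alcohol stops at the enal under neutral heterogeneous conditions, so the polymerization-prone 2-amidoacrolein is obtained by filtration and used immediately.

**Step 7**
Reactants: 4 2-(4-methoxybenzyloxy)cyclohexane-1,3-dione; 11 N-(3-oxoprop-1-en-2-yl)-(E)-dec-2-enamide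
Product: 13 (1S,3S,4R,5R)-3-[(E)-dec-2-enamido]-4-hydroxy-1-(4-methoxybenzyloxy)bicyclo[3.3.1]nonane-8,9-dione (core numbering; amide equatorial/exo at C3, hydroxyl axial at C4 and syn to C9), via 2-[(E)-dec-2-enamido]-3-[1-(4-methoxybenzyloxy)-2,6-dioxocyclohexyl]propanal 12 (not isolated)
Conditions: (R)-TRIP (10 mol%), PhMe, 0 °C → rt
Reagents that add atoms: none
Why: The enol of 4 adds through its oxygenated carbon (core C1) to the unsubstituted β-carbon of 11 in an acid-catalysed Michael addition (forming C1–C2), giving triketo aldehyde 12, whose C1 is still prochiral and whose α-amido aldehyde centre C3 epimerizes freely through its enol. The phosphoric acid then enolizes one of the two enantiotopic ketones toward its only enolizable side, and that α-carbon (C5) adds to the aldehyde (forming C4–C5); this intramolecular aldol closes ring A in the 6-(enolendo)-exo-trig mode, and the reacting ketone becomes the C9 bridge. The closest known reaction type is the Michael–aldol α,α′-annulation of 2-substituted cyclohexane-1,3-diones with enals to bicyclo[3.3.1]nonane ketols, including its Brønsted-acid- and amine-catalysed desymmetrizing variants. C1 and C5 are set together by the catalyst's choice between the enantiotopic carbonyls; C3 is set by dynamic resolution in the chair-like transition state, where the amide must be equatorial because the axial (endo) position points into ring B toward C7; C4 is set by the bifunctional acid bridging the enol O–H and the aldehyde oxygen, which places the new hydroxyl axial and syn to C9, where it can also hydrogen-bond to the C9 carbonyl in the product. The step needs C- over O-alkylation (the oxa-Michael adduct is reversible), a single aldol regiochemistry (the other α-position of each ketone is the quaternary C1) and no dehydration (a C4=C5 alkene would be a bridgehead enone), so enantioselection is the only open selectivity.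

**Step 8**
Reactants: 13 bicyclic ketol
Product: 14 C4 tert-butyldimethylsilyl ether of 13
Conditions: TBSOTf, 2,6-lutidine, CH2Cl2, −78 → 0 °C
Reagents that add atoms: tert-butyldimethylsilyl triflate, CC(C)(C)[Si](C)(C)OS(=O)(=O)C(F)(F)F
Why: Silylation with a silyl triflate and a hindered pyridine base caps the axial, hydrogen-bonded C4 hydroxyl, which blocks retro-aldol opening of the β-hydroxy ketone in the basic steps that follow.

**Step 9**
Reactants: 14 C4 TBS ether
Product: 15 C8 trimethylsilyl enol ether (C7=C8–OSiMe3) of 14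
Conditions: TMSOTf, Et3N, CH2Cl2, 0 °C; cold aq. NaHCO3
Reagents that add atoms: trimethylsilyl triflate, C[Si](C)(C)OS(=O)(=O)C(F)(F)F
Why: Soft enolization (silyl triflate/amine) can deprotonate only C7, because the other α-carbon of the C8 ketone is the quaternary C1 and the C9 ketone is flanked by C1 and the bridgehead C5 (Bredt's rule); adventitious silylation of the amide is reversed on aqueous work-up.

**Step 10**
Reactants: 15 C8 trimethylsilyl enol ether
Product: 16 C6=C7 enone (bicyclo[3.3.1]non-6-ene-8,9-dione; C4 OTBS, C1 OPMB)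
Conditions: Pd(OAc)2 (1.1 equiv), MeCN, rt
Reagents that add atoms: none
Why: Saegusa–Ito oxidation: transmetallation of the silyl enol ether to the palladium(II) enolate and syn β-hydride elimination from C6 give the C6=C7 enone, the only possible regioisomer.

**Step 11**
Reactants: 16 C6=C7 enone
Product: 17 exo C6–C7 epoxy ketone (oxirane oxygen syn to the C9 bridge; C8 and C9 ketones)
Conditions: TBHP (decane), DBU, CH2Cl2, 0 °C
Reagents that add atoms: tert-butyl hydroperoxide, CC(C)(C)OO
Why: Weitz–Scheffer nucleophilic epoxidation: tert-butylperoxide should add to C6 on the exo face of ring B (syn to the one-carbon C9 bridge, anti to the axial C5–C4 bond and away from the C2–C3–C4 bridge) and the enolate closes the oxirane on the same face, which sets C6 and C7, while the hydroxide-free medium limits retro-Claisen attack on the non-enolizable C8/C9 1,3-diketone.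

**Step 12**
Reactants: 17 exo C6–C7 epoxy ketone
Product: 19 allylic alcohol (C6–OH syn to C9, C7=C8 alkene, C9 ketone; C4 OTBS, C1 OPMB), via C8 hydrazone of the epoxy ketone 18 (not isolated)
Conditions: N2H4·H2O, AcOH (cat.), MeOH, 0 °C → rt
Reagents that add atoms: none
Why: Wharton transposition: hydrazine should condense with the epoxide-activated C8 carbonyl (the C9 carbonyl is screened by the quaternary C1, the bridgehead C5, the axial C4 silyl ether and the exo oxirane), the hydrazone opens the epoxide to a vinyl diazene, and loss of N2 leaves the C7=C8 alkene; the C6–O bond is never broken, so C6 keeps the configuration set in step 11.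

**Step 13**
Reactants: 19 allylic alcohol, C4 TBS ether
Product: 20 C4,C6-diol (C7=C8 alkene, C9 ketone, C1 OPMB)
Conditions: HF·pyridine, pyridine, THF, 0 °C → rt
Reagents that add atoms: none
Why: Fluoride-mediated Si–O cleavage with pyridine-buffered HF is non-basic, so neither β-hydroxy ketone should undergo retro-aldol, and it is done before the acid-sensitive oxirane is in place.

**Step 14**
Reactants: 20 C4,C6-diol
Product: 21 C7–C8 exo-epoxide (oxirane syn to C6–OH and to C9; C1 OPMB)
Conditions: VO(acac)2 (5 mol%), TBHP, CH2Cl2, 0 °C → rt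
Reagents that add atoms: tert-butyl hydroperoxide, CC(C)(C)OO
Why: Vanadium-catalysed hydroxyl-directed epoxidation: the vanadate ester of the allylic C6 alcohol delivers the peroxide oxygen to C7=C8 on the face of that hydroxyl, which is also the exo face, setting C7 and C8 syn to C6–OH, and the electron-poor dec-2-enamide alkene is not touched.

**Step 15**
Reactants: 21 C7–C8 epoxide, C1 PMB ether
Product: 22 target, (1S,3S,4R,5S,6S,7S,8S) in the core numbering
Conditions: DDQ, CH2Cl2/pH 7 phosphate buffer, 0 °C → rt
Reagents that add atoms: none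
Why: Oxidative PMB cleavage: DDQ abstracts the benzylic hydride of the electron-rich ether and water hydrolyses the oxocarbenium ion, releasing the bridgehead tertiary alcohol under neutral buffered conditions that the oxirane, the ketols and the enamide should tolerate.

**Compound list**
1 | cyclohexane-1,3-dione | O=C1CCCC(=O)C1 | starting material
2 | 2-diazocyclohexane-1,3-dione | [N-]=[N+]=C1C(=O)CCCC1=O | intermediate
3 | 4-methoxybenzyl alcohol | COc1ccc(CO)cc1 | starting material
4 | 2-(4-methoxybenzyloxy)cyclohexane-1,3-dione | O=C1CCCC(=O)C1OCc1ccc(OC)cc1 | intermediate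
5 | DL-serine methyl ester hydrochloride | COC(=O)C(N)CO.Cl | starting material
6 | (E)-dec-2-enoic acid | CCCCCCC/C=C/C(=O)O | starting material
7 | methyl N-[(E)-dec-2-enoyl]-DL-serinate | CCCCCCC/C=C/C(=O)NC(CO)C(=O)OC | intermediate
8 | methyl N-[(E)-dec-2-enoyl]-O-(methylsulfonyl)-DL-serinate | CCCCCCC/C=C/C(=O)NC(COS(C)(=O)=O)C(=O)OC | intermediate
9 | methyl 2-[(E)-dec-2-enamido]acrylate | CCCCCCC/C=C/C(=O)NC(=C)C(=O)OC | intermediate
10 | N-(3-hydroxyprop-1-en-2-yl)-(E)-dec-2-enamide | CCCCCCC/C=C/C(=O)NC(=C)CO | intermediate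
11 | N-(3-oxoprop-1-en-2-yl)-(E)-dec-2-enamide | CCCCCCC/C=C/C(=O)NC(=C)C=O | intermediate
12 | 2-[(E)-dec-2-enamido]-3-[1-(4-methoxybenzyloxy)-2,6-dioxocyclohexyl]propanal (epimerizing at the aldehyde α-carbon) | CCCCCCC/C=C/C(=O)NC(C=O)CC1(OCc2ccc(OC)cc2)C(=O)CCCC1=O | intermediate
13 | (1S,3S,4R,5R)-3-[(E)-dec-2-enamido]-4-hydroxy-1-(4-methoxybenzyloxy)bicyclo[3.3.1]nonane-8,9-dione (core numbering) | CCCCCCC/C=C/C(=O)N[C@H]1C[C@@]2(OCc3ccc(OC)cc3)C(=O)[C@H](CCC2=O)[C@H]1O | intermediate
14 | C4 tert-butyldimethylsilyl ether of 13 | CCCCCCC/C=C/C(=O)N[C@H]1C[C@@]2(OCc3ccc(OC)cc3)C(=O)[C@H](CCC2=O)[C@H]1O[Si](C)(C)C(C)(C)C | intermediate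
15 | C8 trimethylsilyl enol ether (C7=C8) of 14 | CCCCCCC/C=C/C(=O)N[C@H]1C[C@@]2(OCc3ccc(OC)cc3)C(=O)[C@H](CC=C2O[Si](C)(C)C)[C@H]1O[Si](C)(C)C(C)(C)C | intermediate
16 | C6=C7 enone, C8 and C9 ketones, C4 OTBS, C1 OPMB | CCCCCCC/C=C/C(=O)N[C@H]1C[C@@]2(OCc3ccc(OC)cc3)C(=O)[C@H](C=CC2=O)[C@H]1O[Si](C)(C)C(C)(C)C | intermediate
17 | exo C6–C7 epoxy ketone (oxirane syn to C9), C4 OTBS, C1 OPMB | CCCCCCC/C=C/C(=O)N[C@H]1C[C@@]2(OCc3ccc(OC)cc3)C(=O)[C@H]([C@@H]4O[C@@H]4C2=O)[C@H]1O[Si](C)(C)C(C)(C)C | intermediate
18 | C8 hydrazone of epoxy ketone 17 | CCCCCCC/C=C/C(=O)N[C@H]1C[C@@]2(OCc3ccc(OC)cc3)C(=O)[C@H]([C@@H]4O[C@@H]4C2=NN)[C@H]1O[Si](C)(C)C(C)(C)C | intermediate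
19 | allylic alcohol: C6–OH (syn to C9), C7=C8, C9 ketone, C4 OTBS, C1 OPMB | CCCCCCC/C=C/C(=O)N[C@H]1C[C@@]2(OCc3ccc(OC)cc3)C(=O)[C@H]([C@H](O)C=C2)[C@H]1O[Si](C)(C)C(C)(C)C | intermediate
20 | C4,C6-diol: C7=C8, C9 ketone, C1 OPMB | CCCCCCC/C=C/C(=O)N[C@H]1C[C@@]2(OCc3ccc(OC)cc3)C(=O)[C@H]([C@H](O)C=C2)[C@H]1O | intermediate
21 | C7–C8 exo-epoxide of 20 | CCCCCCC/C=C/C(=O)N[C@H]1C[C@@]2(OCc3ccc(OC)cc3)C(=O)[C@H]([C@H](O)[C@@H]4O[C@@H]42)[C@H]1O | intermediate
22 | target | CCCCCCC/C=C/C(=O)N[C@H]1C[C@@]2(O)C(=O)[C@H]([C@H](O)[C@@H]3O[C@@H]32)[C@H]1O | target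

**Step count**
Total: 15 steps. Longest linear sequence: 13 steps (steps 3–15, from DL-serine methyl ester hydrochloride); the dione branch (steps 1–2) joins at step 7.

**Steps most likely to fail**

Step 7. What may go wrong: the acid does not distinguish the two enantiotopic ketones well enough, so enantiomeric purity is low, or oligomerization of 11 outruns its capture by the dione. Fallback (resolution in place of asymmetric catalysis): setting out from 4 and 11, the Michael addition is run alone with catalytic DABCO in THF and the triketo aldehyde 12 is isolated. An achiral acid (diphenyl phosphate, PhMe) then closes ring A to the racemic ketol F1, which is resolved by preparative chromatography on a chiral stationary phase. The wanted enantiomer is 13, where the route is rejoined, and the enantiomeric ketol F2 is set aside.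

Step 11. What may go wrong: the peroxide anion adds to the C9 or C8 carbonyl and the non-enolizable 1,3-diketone opens by retro-Claisen cleavage, or addition takes place on the endo face. Fallback (remove the C8 carbonyl before any oxygen or nitrogen nucleophile is used, then oxidize the allylic C–H): setting out from 14, KHMDS (2.2 equiv) and N-(5-chloro-2-pyridyl)triflimide in THF at −78 °C give the C8 enol triflate F3. Reduction with Pd(OAc)2/PPh3, Bu3N and HCO2H in DMF gives the C7=C8 alkene F4. Allylic hydroxylation with SeO2 (cat.)/TBHP in CH2Cl2 then gives 19, where the route is rejoined; C6 is the only allylic C–H position, and the ene/[2,3]-sigmatropic sequence runs suprafacially on the exo face. Steps 9–12 are bypassed.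

Step 12. What may go wrong: hydrazine condenses at the bridging C9 carbonyl or cleaves the 1,3-diketone, or the hydrazone does not fragment cleanly. Fallback (reductive epoxide opening, then deoxygenation of C8 through the enol triflate): setting out from 17, SmI2 in THF/MeOH at −78 °C cleaves the C7–O bond of the α,β-epoxy ketone to the β-hydroxy ketone F5 with the C6 carbinol unchanged; loss of the C1 ether would need a bridgehead enolate and is not expected. TBSOTf/2,6-lutidine gives the bis-silyl ether F6, KHMDS with N-(5-chloro-2-pyridyl)triflimide gives the enol triflate F7, and Pd-catalysed formate reduction gives the bis-silylated alkene F8. HF·pyridine removes both silyl groups to give 20, where the route is rejoined; step 13 is absorbed.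

**Further compounds**
F1 | step 7 | racemic ketol (13 and its enantiomer, 1:1) | CCCCCCC/C=C/C(=O)N[C@H]1C[C@@]2(OCc3ccc(OC)cc3)C(=O)[C@H](CCC2=O)[C@H]1O.CCCCCCC/C=C/C(=O)N[C@@H]1C[C@]2(OCc3ccc(OC)cc3)C(=O)[C@@H](CCC2=O)[C@@H]1O
F2 | step 7 | enantiomeric ketol (ent-13) | CCCCCCC/C=C/C(=O)N[C@@H]1C[C@]2(OCc3ccc(OC)cc3)C(=O)[C@@H](CCC2=O)[C@@H]1O
F3 | step 11 | C8 enol triflate (C7=C8–OTf) of 14 | CCCCCCC/C=C/C(=O)N[C@H]1C[C@@]2(OCc3ccc(OC)cc3)C(=O)[C@H](CC=C2OS(=O)(=O)C(F)(F)F)[C@H]1O[Si](C)(C)C(C)(C)C
F4 | step 11 | C7=C8 alkene with C6 methylene, C9 ketone, C4 OTBS, C1 OPMB | CCCCCCC/C=C/C(=O)N[C@H]1C[C@@]2(OCc3ccc(OC)cc3)C(=O)[C@H](CC=C2)[C@H]1O[Si](C)(C)C(C)(C)C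
F5 | step 12 | β-hydroxy ketone: C6–OH (syn to C9), C7 methylene, C8 and C9 ketones, C4 OTBS, C1 OPMB | CCCCCCC/C=C/C(=O)N[C@H]1C[C@@]2(OCc3ccc(OC)cc3)C(=O)[C@H]([C@H](O)CC2=O)[C@H]1O[Si](C)(C)C(C)(C)C
F6 | step 12 | C4,C6-bis(TBS) ether of F5 | CCCCCCC/C=C/C(=O)N[C@H]1C[C@@]2(OCc3ccc(OC)cc3)C(=O)[C@H]([C@H](O[Si](C)(C)C(C)(C)C)CC2=O)[C@H]1O[Si](C)(C)C(C)(C)C
F7 | step 12 | C8 enol triflate (C7=C8–OTf) of F6 | CCCCCCC/C=C/C(=O)N[C@H]1C[C@@]2(OCc3ccc(OC)cc3)C(=O)[C@H]([C@H](O[Si](C)(C)C(C)(C)C)C=C2OS(=O)(=O)C(F)(F)F)[C@H]1O[Si](C)(C)C(C)(C)C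
F8 | step 12 | C7=C8 alkene, C4,C6-bis(TBS) ether, C1 OPMB | CCCCCCC/C=C/C(=O)N[C@H]1C[C@@]2(OCc3ccc(OC)cc3)C(=O)[C@H]([C@H](O[Si](C)(C)C(C)(C)C)C=C2)[C@H]1O[Si](C)(C)C(C)(C)C
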